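**Atom numbering.** Ring A (the benzoate): C1 CO2Me, C2 CH3, C3 H, C4 OH, C5 CH2OH, C6 ether oxygen. Ring B (the arene of the phthalide): C1' ether oxygen, C2' CH3, C3' lactone CH2, C4' lactone carbonyl, C5' OH, C6' OH.

**Assumption.** 3-Fluoro-5-methylphenol and 3,4,5-trihydroxybenzaldehyde (hydrate, dried) are taken as purchasable; the target is achiral, so no step has to set configuration.

## Analysis of the target

The target is a diaryl ether of a pentasubstituted methyl benzoate (ring A) and a hexasubstituted benzene fused to a five-membered lactone (ring B, a phthalide). It has no stereocentre. The ether oxygen joins C6 and C1', and both carbons have two substituted neighbours (C1 ester and C5 CH2OH; C2' methyl and C6' hydroxyl), so the C–O–C unit is tetra-ortho-substituted. Several groups are sensitive: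

- the C5'/C6' catechol oxidises in air under base;
- the C5 hydroxymethyl, flanked by the C4 hydroxyl and the C6 ether oxygen, ionises easily to a quinone methide under acid or heat;
- the lactone and the methyl ester are base-labile, and the C6' hydroxyl lies close enough to the ring A ester to close a seven-membered depsidone.

The synthesis is hard for two reasons: the crowded ether, and the placing of six different substituents around ring B. The plan rests on one feature of ring B. The lactone carbonyl carbon is bound to C4', which is ortho to the C5' hydroxyl and ortho to the C3' CH2O, so the lactone is a salicylic acid esterified by its neighbouring hydroxymethyl. Without that carbon, C4' is the only unsubstituted position of ring B and sits exactly where a phenoxide delivers CO2. A second feature helps with the ether: C6 lies between C1 and C5, and both can carry a carbonyl group if C5 is held at the aldehyde level.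

## Retrosynthetic reasoning

**17 to 16.** The C4 hydroxyl and the C5 hydroxymethyl of ring A are tied back as an isopropylidene ketal. The carboxylation uses a phenoxide, and ring A must not offer one, since its C3 position is free and ortho to the C4 oxygen. The ketal also masks the most acid-sensitive benzylic alcohol and is removed by dilute aqueous acid that leaves lactone and ester alone.

**16 to 13 and 14 (through 15).** Two bonds are cut: C4'–C(=O) and the acyl–oxygen bond of the lactone. This is the only place on ring B where a carbon can be removed to leave a position that is both unsubstituted and ortho to a phenol. The gain is that the most crowded carbon of the hexasubstituted ring arrives last, as carbon dioxide 14, after the ether exists. The forward reaction must carboxylate the catecholate of 13 at C4' and let the acid 15 close on the C3' hydroxymethyl.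

**13 to 12 to 11.** The ketal comes from the free ortho-hydroxybenzyl alcohol of 12. Both benzylic alcohols of 12 are traced to aldehydes in 11. Holding C5 and C3' as aldehydes serves two purposes: the C5 aldehyde activates the ether-forming step, and no benzylic alcohol is present while acid removes the protecting groups.

**11 to 10.** The three phenolic hydroxyls are unmasked from a methoxymethyl ether on ring A and a diphenylmethylene ketal on ring B. Both are acid-labile and both fall in one operation on a substrate that has only aldehydes, an ester and an ether.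

**10 to 5 and 9.** The C6–O bond is cut, with the oxygen kept on ring B. In 5 the leaving fluoride at C6 is flanked by the C1 ester and the C5 aldehyde, so the ether forms by addition–elimination without a metal. The reverse polarity was not chosen: a ring A 2-hydroxybenzoate would offer a chelated, doubly flanked phenol, and the electron-rich ring B cannot be made an electrophile. A copper-mediated union of two doubly ortho-substituted partners is less dependable than attack on a fluoride between two acceptors.

**5 to 4 to 3 to 2 to 1.** The ester is traced to a bromide (carbonylation), the aldehyde to a C–H bond between fluorine and the protected oxygen (directed metalation, formylation), and the bromide to para-bromination of phenol 1. Each substituent enters at a position dictated by the groups already present.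

**9 to 8 to 7 to 6.** The C2' methyl is traced to a bromide (cross-coupling), the bromide to bromination next to the free hydroxyl of 7, and 7 to the symmetrical trihydroxy aldehyde 6. A ketal can only bridge two adjacent oxygens of 6, which leaves one terminal hydroxyl free: the future ether oxygen.

## Alternatives that were turned down

**Alternative 1:** oxygen insertion into a xanthone. The disconnection removes the oxygen between the ester carbonyl and C6' of depsidone A1, leading back to xanthone A2, in which the ether is part of a pyranone ring. In the forward key step a peracid or alkaline peroxide adds to the xanthone carbonyl and the ortho-hydroxylated ring B carbon C6' migrates to oxygen, giving the seven-membered lactone A1. Methanolysis then sets the methyl ester and the C6' phenol together.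
- For it: the ether bond is closed inside a ring, which is easier than any intermolecular union of crowded partners. On this point it is as strong as or stronger than the chosen plan.
- Against it: the carbonyl of A2 is a vinylogous carbonate, conjugated to the pyran oxygen and chelated by the C5' hydroxyl, so peroxide addition is poor. Alkaline peroxide would also open the phthalide and the acetate and can oxidise the phenol. The ring expansion to a seven-membered lactone is uphill in strain. A2 itself, fully substituted and already carrying the phthalide, needs a long synthesis, and the mesylate and acetate remain to be removed.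
- Comparison: the chosen plan answers the ether problem with a fluoride between two carbonyl groups. Its single uncertain step is a carboxylation of a simple catechol, not an oxidation of a finished tetracycle.

**Alternative 2:** benzannulation of ring A. Ring A is cut into diazo keto ester A4 and the ring B aryl ynol ether A5. Photolysis of A4 causes a Wolff shift to vinylketene A6. A6 adds to A5 in a [2+2] step (C4–C5 and C1–C6), and four-electron opening then six-electron closure (C3–C4) gives phenol A3.
- For it: the connectivity of the partners fixes all substituents of ring A, and the ether oxygen travels on the alkyne, so no bond to a hindered aryl carbon is made. Here it is stronger than the chosen plan.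
- Against it: A5 is an alkynyl ether of a hindered phenol that bears a lactone, and the usual ynol ether preparations use strong-base eliminations. An aryloxy alkyne is a weaker donor than an alkoxy alkyne. A6 carries an ester on the ketene carbon and can react as an oxadiene in a [4+2] mode or dimerise. A4 is a 2-diazo-1,3-dicarbonyl compound, a class that rearranges sluggishly. A3 then needs two deprotections, one a hydrogenolysis next to a benzylic alcohol.
- Comparison: both partners require multi-step syntheses. The chosen plan builds both rings from commercial arenes by substitution chemistry.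

**Alternative 3:** annulation of ring B onto a butenolide. Ring B is cut at C2'–C3' and C4'–C5' into sulfonyl enoate A8 and furan-2(5H)-one A9. The sulfonyl carbanion of A8 adds to A9, the lactone enolate closes on the ester carbon, and loss of sulfinate aromatises to A7.
- For it: the lactone carbonyl is built in from the start, so no hot carboxylation of a sensitive hydroxybenzyl alcohol is needed. Here it is stronger than the chosen plan.
- Against it: A8 is a tetrasubstituted enol ether of defined geometry that carries the ring A aryloxy group, so the hindered C–O bond problem is moved, not removed. Its carbanion is tertiary. A9 is deprotonated at C5 under base and polymerises. A benzyl ether remains to be hydrogenolysed.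
- Comparison: making A8 would take more steps than the whole ring B sequence of the chosen plan, which in exchange accepts one risky but very short final carbon delivery.

Key step: step 12

## Route

**Step 1**
Reactants: 1 3-fluoro-5-methylphenol
Product: 2 4-bromo-3-fluoro-5-methylphenol
Conditions: NBS, MeCN, 0 °C
Reagents that add atoms: N-bromosuccinimide, O=C1CCC(=O)N1Br
Why: Electrophilic aromatic bromination; the hydroxyl directs para, that carbon is also ortho to fluorine and methyl, and the polar solvent favours para over ortho attack.

**Step 2**
Reactants: 2 4-bromo-3-fluoro-5-methylphenol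
Product: 3 2-bromo-1-fluoro-5-(methoxymethoxy)-3-methylbenzene
Conditions: MOMCl, i-Pr2NEt, CH2Cl2, 0 °C→rt
Reagents that add atoms: chloromethyl methyl ether, COCCl
Why: O-Alkylation of the phenol (MOM protection); the acetal ether later cooperates with fluorine in the metalation and prevents a phenoxide from deactivating the substitution of step 8.

**Step 3**
Reactants: 3 2-bromo-1-fluoro-5-(methoxymethoxy)-3-methylbenzene
Product: 4 3-bromo-2-fluoro-6-(methoxymethoxy)-4-methylbenzaldehyde
Conditions: LiN(i-Pr)2, THF, −78 °C; DMF; aq NH4Cl
Reagents that add atoms: N,N-dimethylformamide, CN(C)C=O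
Why: Directed ortho-metalation and formylation; the C–H between F and OMOM is the most acidic and the only one both groups direct to, a lithium amide leaves the C–Br bond unexchanged, and at −78 °C the ortho-fluoro aryllithium does not lose LiF.

**Step 4**
Reactants: 4 3-bromo-2-fluoro-6-(methoxymethoxy)-4-methylbenzaldehyde
Product: 5 methyl 2-fluoro-3-formyl-4-(methoxymethoxy)-6-methylbenzoate
Conditions: Pd(OAc)2, Xantphos, CO (1 atm), MeOH, Et3N, toluene, 80 °C
Reagents that add atoms: carbon monoxide, [C-]#[O+]; methanol, CO
Why: Palladium-catalysed methoxycarbonylation of an aryl bromide (oxidative addition to zerovalent palladium, CO insertion, methanolysis of the acyl palladium); the wide-bite-angle ligand handles ortho-substituted bromides at low pressure, and an amine base instead of an alkoxide spares the C–F bond.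

**Step 5**
Reactants: 6 3,4,5-trihydroxybenzaldehyde
Product: 7 7-hydroxy-2,2-diphenyl-1,3-benzodioxole-5-carbaldehyde
Conditions: Ph2CCl2, Ph2O, 175 °C
Reagents that add atoms: dichlorodiphenylmethane, ClC(Cl)(c1ccccc1)c1ccccc1
Why: Ketalisation of a catechol unit with a gem-dichloride; only adjacent hydroxyls can close the dioxole, and because 6 is symmetrical both ways of doing so give the same product with one terminal hydroxyl free.

**Step 6**
Reactants: 7 7-hydroxy-2,2-diphenyl-1,3-benzodioxole-5-carbaldehyde
Product: 8 6-bromo-7-hydroxy-2,2-diphenyl-1,3-benzodioxole-5-carbaldehyde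
Conditions: NBS, i-Pr2NH (10 mol %), CH2Cl2, 0 °C
Reagents that add atoms: N-bromosuccinimide, O=C1CCC(=O)N1Br
Why: Amine-mediated ortho-selective bromination of a phenol; the hydrogen-bonded N-bromoamine delivers bromine to the single free ortho position (C6), in line with bromination of 3-hydroxy-4-alkoxybenzaldehydes between hydroxyl and formyl.

**Step 7**
Reactants: 8 6-bromo-7-hydroxy-2,2-diphenyl-1,3-benzodioxole-5-carbaldehyde
Product: 9 7-hydroxy-6-methyl-2,2-diphenyl-1,3-benzodioxole-5-carbaldehyde
Conditions: MeB(OH)2, Pd(dppf)Cl2, K2CO3, dioxane–H2O, 95 °C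
Reagents that add atoms: methylboronic acid, CB(O)O
Why: Suzuki–Miyaura methylation; the ortho formyl group eases oxidative addition, and the free phenol is tolerated with extra base.

**Step 8**
Reactants: 5 methyl 2-fluoro-3-formyl-4-(methoxymethoxy)-6-methylbenzoate; 9 7-hydroxy-6-methyl-2,2-diphenyl-1,3-benzodioxole-5-carbaldehyde
Product: 10 methyl 3-formyl-2-[(6-formyl-5-methyl-2,2-diphenyl-1,3-benzodioxol-4-yl)oxy]-4-(methoxymethoxy)-6-methylbenzoate
Conditions: K2CO3, DMF, 70 °C
Reagents that add atoms: none
Why: Nucleophilic aromatic substitution (addition–elimination); the phenoxide of 9 adds to the C–F carbon flanked by formyl and ester, the Meisenheimer anion is delocalised into both carbonyl groups, and fluoride suits a mechanism whose slow step is the addition, so the tetra-ortho-substituted ether forms without a metal.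

**Step 9**
Reactants: 10 (the protected dialdehyde)
Product: 11 methyl 3-formyl-2-(5-formyl-2,3-dihydroxy-6-methylphenoxy)-4-hydroxy-6-methylbenzoate
Conditions: TFA–H2O (9:1), 0 °C→rt
Reagents that add atoms: none
Why: Acid hydrolysis of the MOM acetal and of the diphenylmethylene ketal in one operation; at the dialdehyde stage no benzylic alcohol is present to ionise, and the hindered methyl ester and the diaryl ether are inert.

**Step 10**
Reactants: 11 (the dialdehyde triphenol)
Product: 12 methyl 2-[2,3-dihydroxy-5-(hydroxymethyl)-6-methylphenoxy]-4-hydroxy-3-(hydroxymethyl)-6-methylbenzoate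
Conditions: NaBH4, THF–MeOH, 0 °C, argon; pH 6 buffer
Reagents that add atoms: none
Why: Borohydride reduction of both aryl aldehydes; the ester is untouched, and low temperature with near-neutral work-up keeps the two hydroxybenzyl alcohols from forming quinone methides.

**Step 11**
Reactants: 12 (the pentol)
Product: 13 methyl 5-[2,3-dihydroxy-5-(hydroxymethyl)-6-methylphenoxy]-2,2,7-trimethyl-4H-1,3-benzodioxine-6-carboxylate
Conditions: 2,2-dimethoxypropane, PPTS (cat.), acetone, rt; NaHCO3
Reagents that add atoms: 2,2-dimethoxypropane, COC(C)(C)OC
Why: Acid-catalysed transketalisation; only the ortho-hydroxybenzyl alcohol of ring A closes a six-membered ketal under mild catalysis, a catechol needs forcing conditions to form its five-membered ketal, and any acyclic mixed ketal at the ring B alcohol reverts on work-up.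

**Step 12**
Reactants: 13 (ring B catechol benzyl alcohol, ring A acetonide); 14 carbon dioxide
Product: 16 methyl 5-[(6,7-dihydroxy-4-methyl-1-oxo-1,3-dihydro-2-benzofuran-5-yl)oxy]-2,2,7-trimethyl-4H-1,3-benzodioxine-6-carboxylate, via hydroxy acid 15 (not isolated)
Conditions: KHCO3, CO2 (10 bar), DMF, 110 °C; K2CO3, MeOH, rt; aq HCl to pH 3, 0 °C→rt
Reagents that add atoms: none
Why: Kolbe–Schmitt carboxylation followed by lactonisation: bicarbonate converts the ring B catechol of 13 into its potassium phenoxide, which binds 14 through the cation. The C5' phenoxide attacks CO2 with its ortho carbon C4' through a potassium-bridged six-membered transition state, and the resulting cyclohexadienone carboxylate loses the C4' proton and rearomatises to the salicylate; the closest known cases are the bicarbonate carboxylations of pyrogallol and catechol. Regiochemistry is fixed by the substitution pattern, because C4' is the only ring B carbon that still bears hydrogen, and it is ortho to the C5' oxygen and para to the donating ether oxygen at C1'. Ring A cannot compete because its phenol is locked in the acetonide and an aryl ether does not undergo this reaction. On acidification the C3' hydroxymethyl oxygen adds to the carboxyl carbon of 15 (5-exo-trig) and water is lost, closing the five-membered lactone as 2-(hydroxymethyl)benzoic acids do spontaneously. O-Carboxylation of the benzylic alcohol or the phenols is reversible and these carbonates fall apart on acidification. If the C6' phenoxide attacks the ring A ester and closes a depsidone, the methanolic carbonate treatment before acidification reopens it to the methyl ester. No stereocentre is formed.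

**Step 13**
Reactants: 16 (the acetonide of the target)
Product: 17 methyl 2-[(6,7-dihydroxy-4-methyl-1-oxo-1,3-dihydro-2-benzofuran-5-yl)oxy]-4-hydroxy-3-(hydroxymethyl)-6-methylbenzoate (CNP0220419.0)
Conditions: AcOH–H2O–THF (3:1:1), 40 °C
Reagents that add atoms: none
Why: Acid hydrolysis of the isopropylidene ketal; water is the only nucleophile present, so the easily ionised C5 benzylic position returns the alcohol, and lactone and ester are stable to dilute acetic acid.

## Compound list

1 | 3-fluoro-5-methylphenol | Cc1cc(O)cc(F)c1 | starting material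
2 | 4-bromo-3-fluoro-5-methylphenol | Cc1cc(O)cc(F)c1Br | intermediate
3 | 2-bromo-1-fluoro-5-(methoxymethoxy)-3-methylbenzene | COCOc1cc(C)c(Br)c(F)c1 | intermediate
4 | 3-bromo-2-fluoro-6-(methoxymethoxy)-4-methylbenzaldehyde | COCOc1cc(C)c(Br)c(F)c1C=O | intermediate
5 | methyl 2-fluoro-3-formyl-4-(methoxymethoxy)-6-methylbenzoate | COC(=O)c1c(C)cc(OCOC)c(C=O)c1F | intermediate
6 | 3,4,5-trihydroxybenzaldehyde | O=Cc1cc(O)c(O)c(O)c1 | starting material
7 | 7-hydroxy-2,2-diphenyl-1,3-benzodioxole-5-carbaldehyde | O=Cc1cc(O)c2OC(c3ccccc3)(c3ccccc3)Oc2c1 | intermediate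
8 | 6-bromo-7-hydroxy-2,2-diphenyl-1,3-benzodioxole-5-carbaldehyde | O=Cc1cc2OC(c3ccccc3)(c3ccccc3)Oc2c(O)c1Br | intermediate
9 | 7-hydroxy-6-methyl-2,2-diphenyl-1,3-benzodioxole-5-carbaldehyde | O=Cc1cc2OC(c3ccccc3)(c3ccccc3)Oc2c(O)c1C | intermediate
10 | methyl 3-formyl-2-[(6-formyl-5-methyl-2,2-diphenyl-1,3-benzodioxol-4-yl)oxy]-4-(methoxymethoxy)-6-methylbenzoate | COC(=O)c1c(C)cc(OCOC)c(C=O)c1Oc1c(C)c(C=O)cc2OC(c3ccccc3)(c3ccccc3)Oc12 | intermediate
11 | methyl 3-formyl-2-(5-formyl-2,3-dihydroxy-6-methylphenoxy)-4-hydroxy-6-methylbenzoate | COC(=O)c1c(C)cc(O)c(C=O)c1Oc1c(C)c(C=O)cc(O)c1O | intermediate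
12 | methyl 2-[2,3-dihydroxy-5-(hydroxymethyl)-6-methylphenoxy]-4-hydroxy-3-(hydroxymethyl)-6-methylbenzoate | COC(=O)c1c(C)cc(O)c(CO)c1Oc1c(C)c(CO)cc(O)c1O | intermediate
13 | methyl 5-[2,3-dihydroxy-5-(hydroxymethyl)-6-methylphenoxy]-2,2,7-trimethyl-4H-1,3-benzodioxine-6-carboxylate | COC(=O)c1c(C)cc2OC(C)(C)OCc2c1Oc1c(C)c(CO)cc(O)c1O | intermediate
14 | carbon dioxide | O=C=O | starting material
15 | 2,3-dihydroxy-6-(hydroxymethyl)-4-{[6-(methoxycarbonyl)-2,2,7-trimethyl-4H-1,3-benzodioxin-5-yl]oxy}-5-methylbenzoic acid | COC(=O)c1c(C)cc2OC(C)(C)OCc2c1Oc1c(C)c(CO)c(C(=O)O)c(O)c1O | intermediate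
16 | methyl 5-[(6,7-dihydroxy-4-methyl-1-oxo-1,3-dihydro-2-benzofuran-5-yl)oxy]-2,2,7-trimethyl-4H-1,3-benzodioxine-6-carboxylate | COC(=O)c1c(C)cc2OC(C)(C)OCc2c1Oc1c(C)c2COC(=O)c2c(O)c1O | intermediate
17 | methyl 2-[(6,7-dihydroxy-4-methyl-1-oxo-1,3-dihydro-2-benzofuran-5-yl)oxy]-4-hydroxy-3-(hydroxymethyl)-6-methylbenzoate | COC(=O)c1c(C)cc(O)c(CO)c1Oc1c(C)c2c(c(O)c1O)C(=O)OC2 | target

## Step count and least certain steps

Total: 13 steps. Longest linear sequence: 10 steps (steps 1–4 and 8–13); the ring B branch (steps 5–7) is three steps.

**Step 12 (key step).** The most likely failure is condensation of the ring B hydroxybenzyl alcohol at the temperature the carboxylation needs. The C3' hydroxymethyl is para to the C6' phenoxide, so hydroxide can be lost to give a quinone methide that alkylates other phenoxides. The carboxylation is also reversible and may stop at low conversion. The fallback brings in the lactone carbon by palladium chemistry before the ether is made; it sets out from 9 and comes back at 17.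
- Aldehyde 9 is reduced (NaBH4, MeOH) to 6-(hydroxymethyl)-5-methyl-2,2-diphenyl-1,3-benzodioxol-4-ol F1.
- NBS brominates the single remaining ring position, para to the phenol, giving 7-bromo-6-(hydroxymethyl)-5-methyl-2,2-diphenyl-1,3-benzodioxol-4-ol F2.
- Carbonylative lactonisation of this 2-bromobenzyl alcohol (Pd(OAc)2, Xantphos, CO, Et3N, toluene, 100 °C) gives 5-hydroxy-4-methyl-6,7-(diphenylmethylenedioxy)-2-benzofuran-1(3H)-one F3.
- Its phenoxide displaces fluoride from 5 (K2CO3, DMF) to give methyl 3-formyl-4-(methoxymethoxy)-6-methyl-2-{[4-methyl-1-oxo-6,7-(diphenylmethylenedioxy)-1,3-dihydro-2-benzofuran-5-yl]oxy}benzoate F4.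
- TFA–H2O removes both protecting groups to give methyl 2-[(6,7-dihydroxy-4-methyl-1-oxo-1,3-dihydro-2-benzofuran-5-yl)oxy]-3-formyl-4-hydroxy-6-methylbenzoate F5.
- NaBH4 at 0 °C reduces the aldehyde, not the lactone or ester, and gives 17.

**Step 8.** The substitution at the congested C–F carbon may be slow enough that the phenoxide instead attacks the ester (acyl transfer or O-methylation by the methyl ester). The fallback makes the ether before the ester exists; it sets out from 4 and 9 and comes back at 10. Bromo aldehyde 4 and phenol 9 are joined by the same addition–elimination (Cs2CO3, DMF, 90 °C; activation by the ortho formyl group) to give 3-bromo-2-[(6-formyl-5-methyl-2,2-diphenyl-1,3-benzodioxol-4-yl)oxy]-6-(methoxymethoxy)-4-methylbenzaldehyde F6. Its bromide is then methoxycarbonylated (Pd(OAc)2, Xantphos, CO, MeOH, Et3N) to 10.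

**Step 4.** The fluoride of the product lies between two carbonyl groups and may be displaced by methanol during the carbonylation. Oxidative addition at the doubly ortho-substituted bromide may also be slow. The fallback replaces catalysis by halogen–metal exchange; it sets out from 4 and comes back at 5.
- The aldehyde is masked (HC(OMe)3, PPTS, MeOH) as 2-bromo-4-(dimethoxymethyl)-3-fluoro-5-(methoxymethoxy)-1-methylbenzene F7.
- Bromine–lithium exchange (n-BuLi, THF, −78 °C) and trapping with methyl chloroformate give methyl 3-(dimethoxymethyl)-2-fluoro-4-(methoxymethoxy)-6-methylbenzoate F8.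
- Dilute aqueous HCl in THF at 0 °C hydrolyses the dimethyl acetal faster than the aryl MOM ether and gives 5.

**Step 6.** Bromination may also occur para to the hydroxyl, at the carbon between the ketal oxygen and the formyl group, which would put the methyl group in the wrong place. The fallback uses a sigmatropic delivery that can only reach the ortho carbon; it sets out from 7 and comes back at 9. Phenol 7 is treated with the chlorosulfonium salt from Me2S and N-chlorosuccinimide and then Et3N (Gassman ortho-alkylation, [2,3]-shift of the aryloxysulfonium ylide) to give 7-hydroxy-6-[(methylsulfanyl)methyl]-2,2-diphenyl-1,3-benzodioxole-5-carbaldehyde F9. Desulfurisation with deactivated Raney Ni in acetone–EtOH gives 9.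

**Step 11.** Acid-induced ionisation of the two hydroxybenzyl alcohols of 12 (ether formation, oligomerisation) or partial ketalisation of the catechol may erode the yield, and 12 itself is air-sensitive. The fallback keeps the catechol protected until the acetonide is in place; it sets out from 10 and comes back at 13.
- The aryl MOM ether alone is cleaved (TMSOTf, 2,2'-bipyridyl, CH2Cl2, then water) to give methyl 3-formyl-2-[(6-formyl-5-methyl-2,2-diphenyl-1,3-benzodioxol-4-yl)oxy]-4-hydroxy-6-methylbenzoate F10.
- NaBH4 gives methyl 4-hydroxy-3-(hydroxymethyl)-2-{[6-(hydroxymethyl)-5-methyl-2,2-diphenyl-1,3-benzodioxol-4-yl]oxy}-6-methylbenzoate F11.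
- 2,2-Dimethoxypropane and PPTS give methyl 5-{[6-(hydroxymethyl)-5-methyl-2,2-diphenyl-1,3-benzodioxol-4-yl]oxy}-2,2,7-trimethyl-4H-1,3-benzodioxine-6-carboxylate F12.
- Hydrogenolysis of the diphenylmethylene ketal (H2, Pd/C, EtOAc) gives 13.

## Further compounds

F1 | step 12 | 6-(hydroxymethyl)-5-methyl-2,2-diphenyl-1,3-benzodioxol-4-ol | OCc1cc2OC(c3ccccc3)(c3ccccc3)Oc2c(O)c1C
F2 | step 12 | 7-bromo-6-(hydroxymethyl)-5-methyl-2,2-diphenyl-1,3-benzodioxol-4-ol | OCc1c(Br)c2OC(c3ccccc3)(c3ccccc3)Oc2c(O)c1C
F3 | step 12 | 5-hydroxy-4-methyl-6,7-(diphenylmethylenedioxy)-2-benzofuran-1(3H)-one | Cc1c(O)c2OC(c3ccccc3)(c3ccccc3)Oc2c2C(=O)OCc12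
F4 | step 12 | methyl 3-formyl-4-(methoxymethoxy)-6-methyl-2-{[4-methyl-1-oxo-6,7-(diphenylmethylenedioxy)-1,3-dihydro-2-benzofuran-5-yl]oxy}benzoate | COC(=O)c1c(C)cc(OCOC)c(C=O)c1Oc1c(C)c2COC(=O)c2c2OC(c3ccccc3)(c3ccccc3)Oc12
F5 | step 12 | methyl 2-[(6,7-dihydroxy-4-methyl-1-oxo-1,3-dihydro-2-benzofuran-5-yl)oxy]-3-formyl-4-hydroxy-6-methylbenzoate | COC(=O)c1c(C)cc(O)c(C=O)c1Oc1c(C)c2COC(=O)c2c(O)c1O
F6 | step 8 | 3-bromo-2-[(6-formyl-5-methyl-2,2-diphenyl-1,3-benzodioxol-4-yl)oxy]-6-(methoxymethoxy)-4-methylbenzaldehyde | COCOc1cc(C)c(Br)c(Oc2c(C)c(C=O)cc3OC(c4ccccc4)(c4ccccc4)Oc23)c1C=O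
F7 | step 4 | 2-bromo-4-(dimethoxymethyl)-3-fluoro-5-(methoxymethoxy)-1-methylbenzene | COCOc1cc(C)c(Br)c(F)c1C(OC)OC
F8 | step 4 | methyl 3-(dimethoxymethyl)-2-fluoro-4-(methoxymethoxy)-6-methylbenzoate | COCOc1cc(C)c(C(=O)OC)c(F)c1C(OC)OC
F9 | step 6 | 7-hydroxy-6-[(methylsulfanyl)methyl]-2,2-diphenyl-1,3-benzodioxole-5-carbaldehyde | CSCc1c(C=O)cc2OC(c3ccccc3)(c3ccccc3)Oc2c1O
F10 | step 11 | methyl 3-formyl-2-[(6-formyl-5-methyl-2,2-diphenyl-1,3-benzodioxol-4-yl)oxy]-4-hydroxy-6-methylbenzoate | COC(=O)c1c(C)cc(O)c(C=O)c1Oc1c(C)c(C=O)cc2OC(c3ccccc3)(c3ccccc3)Oc12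
F11 | step 11 | methyl 4-hydroxy-3-(hydroxymethyl)-2-{[6-(hydroxymethyl)-5-methyl-2,2-diphenyl-1,3-benzodioxol-4-yl]oxy}-6-methylbenzoate | COC(=O)c1c(C)cc(O)c(CO)c1Oc1c(C)c(CO)cc2OC(c3ccccc3)(c3ccccc3)Oc12
F12 | step 11 | methyl 5-{[6-(hydroxymethyl)-5-methyl-2,2-diphenyl-1,3-benzodioxol-4-yl]oxy}-2,2,7-trimethyl-4H-1,3-benzodioxine-6-carboxylate | COC(=O)c1c(C)cc2OC(C)(C)OCc2c1Oc1c(C)c(CO)cc2OC(c3ccccc3)(c3ccccc3)Oc12
A1 | alternative 1 | depsidone (seven-membered aryl ester lactone) with ring A acetoxymethyl and mesylate groups and the ring B phthalide | O=C1Oc2c(O)c3C(=O)OCc3c(C)c2Oc2c(COC(C)=O)c(OS(C)(=O)=O)cc(C)c12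
A2 | alternative 1 | xanthone precursor of A1 (carbonyl bound directly to C6' of ring B) | O=C1c2c(O)c3C(=O)OCc3c(C)c2Oc2c(COC(C)=O)c(OS(C)(=O)=O)cc(C)c12
A3 | alternative 2 | methyl 2-{[6,7-bis(benzyloxy)-4-methyl-1-oxo-1,3-dihydro-2-benzofuran-5-yl]oxy}-3-({[tert-butyl(dimethyl)silyl]oxy}methyl)-4-hydroxy-6-methylbenzoate | COC(=O)c1c(C)cc(O)c(CO[Si](C)(C)C(C)(C)C)c1Oc1c(C)c2COC(=O)c2c(OCc2ccccc2)c1OCc1ccccc1
A4 | alternative 2 | methyl 2-diazo-4-methyl-3-oxopent-4-enoate | COC(=O)C(=[N+]=[N-])C(=O)C(C)=C
A5 | alternative 2 | 6,7-bis(benzyloxy)-5-[(3-{[tert-butyl(dimethyl)silyl]oxy}prop-1-yn-1-yl)oxy]-4-methyl-2-benzofuran-1(3H)-one | CC(C)(C)[Si](C)(C)OCC#COc1c(C)c2COC(=O)c2c(OCc2ccccc2)c1OCc1ccccc1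
A6 | alternative 2 | methyl 3-methyl-2-(oxomethylidene)but-3-enoate (vinylketene) | COC(=O)C(=C=O)C(C)=C
A7 | alternative 3 | methyl 5-{[6-(benzyloxy)-7-hydroxy-4-methyl-1-oxo-1,3-dihydro-2-benzofuran-5-yl]oxy}-2,2,7-trimethyl-4H-1,3-benzodioxine-6-carboxylate | COC(=O)c1c(C)cc2OC(C)(C)OCc2c1Oc1c(C)c2COC(=O)c2c(O)c1OCc1ccccc1
A8 | alternative 3 | methyl 5-{[(2Z)-3-(benzyloxy)-4-methoxy-4-oxo-1-[1-(phenylsulfonyl)ethyl]... enyl]oxy} ester, i.e. the (Z)-2-(benzyloxy)-3-(ring A aryloxy)-4-(phenylsulfonyl)pent-2-enoate, racemic at the sulfonyl carbon | COC(=O)/C(OCc1ccccc1)=C(/Oc1c2COC(C)(C)Oc2cc(C)c1C(=O)OC)C(C)S(=O)(=O)c1ccccc1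
A9 | alternative 3 | furan-2(5H)-one | O=C1OCC=C1
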